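Numbering (germacrane): C1 ketone, C2=C3 enol ether, ring oxygen between C3 and C10, Z C4=C5 (C15 methyl), C6 lactone oxygen, C7, C8 ester, C9 hydroxyl, C10 (C14 methyl), C11=C13 and C12 of the methylene lactone.
Cuts, last-formed bond first: the C8 ester; the C12–O6 lactone; O–C3 of the furanone; C1–C2 of the ten-membered carbocycle; then C2–C3, C4=C5, C10–C1, C10–C14 and C7–C11 on a hexose chain.
Enabling feature: the furanone ring C10–C1(=O)–C2=C3–O is the cyclised isomer of the hydroxy ynone C10(OH)–C1(=O)–C2≡C3, so the carbocycle C1–C10 can be closed unbridged at C1–C2 between a C1 thioester and the terminal alkyne carbon C2 of a Z enyne.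
Forward: C5–C10 are C1–C6 of D-glucose; the C7 branch and then C10/C1 are built on the furanose, the lactol is opened to the Z enoate and homologated to the enyne; the rings form in the order carbocycle (step 26), furanone (step 28), lactone (step 31).
Stereochemistry: C6, C8 and C9 are C2, C4 and C5 of D-glucose; C7 is set by hydrogenation anti to the 1,2-acetonide, C10 by a chelation-controlled Grignard addition, and the Z alkene by a Still–Gennari olefination.

Key step: step 26

Remark: centres that form as mixtures and are removed or equilibrated later (alkene geometry of 4, C11 of 7 and 8, the acetal carbon of 13, C10 of 17, the anomeric carbon of 23–25, the lactol carbon of 43, C1 of F2) are left undefined in the SMILES; sugar numbering is used for the furanoses 1–25 and target numbering from 27 on.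

Step 1
Reactants: 1 1,2:5,6-di-O-isopropylidene-α-D-glucofuranose
Product: 2 1,2:5,6-di-O-isopropylidene-α-D-ribo-hexofuranos-3-ulose
Conditions: Dess–Martin periodinane, CH2Cl2, rt
Reagents that add atoms: none
Why: Dess–Martin oxidation of the only free (secondary) alcohol is a standard alcohol-to-ketone oxidation that leaves both acetonides untouched and does not epimerise the flanking centres.

Step 2
Reactants: 2 the 3-ulose; 3 triethyl phosphonoacetate
Product: 4 3-deoxy-3-C-(ethoxycarbonylmethylene)-1,2:5,6-di-O-isopropylidene-α-D-ribo-hexofuranose (E/Z mixture)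
Conditions: NaH, THF, 0 °C → rt
Reagents that add atoms: none
Why: Horner–Wadsworth–Emmons olefination of the strained, electrophilic furanos-3-ulose should proceed readily, and the alkene geometry is of no consequence because both isomers converge in step 3.

Step 3
Reactants: 4 the enoate
Product: 5 3-deoxy-3-C-(ethoxycarbonylmethyl)-1,2:5,6-di-O-isopropylidene-α-D-allofuranose
Conditions: H2 (1 atm), Pd/C (palladium on carbon), EtOAc, rt
Reagents that add atoms: none
Why: Heterogeneous catalytic hydrogenation should deliver hydrogen to the exo (β) face of the bicyclic acetal, anti to the 1,2-O-isopropylidene group, so that the carbon branch at sugar C3 (target C7) ends cis to O2, the allo configuration required.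

Step 4
Reactants: 5 the saturated ester; 6 N,N-dimethylmethyleneiminium iodide (Eschenmoser's salt)
Product: 9 ethyl 2-(3-deoxy-1,2:5,6-di-O-isopropylidene-α-D-allofuranos-3-yl)prop-2-enoate, via Mannich base 7 (not isolated), via trimethylammonium iodide 8 (not isolated)
Conditions: LiN(i-Pr)2, THF, −78 °C; 6, −78 → 0 °C; MeI, rt; aq. NaHCO3
Reagents that add atoms: none
Why: Mannich reaction of the lithium ester enolate with Eschenmoser's salt, exhaustive N-methylation and base-induced β-elimination of trimethylamine (Hofmann-type E1cB) is the standard α-methylenation of esters, and C11 is the only enolisable position.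

Step 5
Reactants: 9 the acrylate
Product: 10 2-(3-deoxy-1,2:5,6-di-O-isopropylidene-α-D-allofuranos-3-yl)prop-2-en-1-ol
Conditions: i-Bu2AlH, CH2Cl2, −78 °C
Reagents that add atoms: none
Why: The aluminium hydride reduces the acrylate ester in 1,2-fashion to the allylic alcohol at low temperature (ester-to-alcohol hydride reduction) without affecting the acetals.

Step 6
Reactants: 10 the allylic alcohol
Product: 11 tert-butyldiphenylsilyl ether of 10
Conditions: TBDPSCl, imidazole, DMF, rt
Reagents that add atoms: tert-butyl(chloro)diphenylsilane, CC(C)(C)[Si](Cl)(c1ccccc1)c1ccccc1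
Why: Imidazole-promoted silylation of the primary allylic alcohol is routine, and the tert-butyldiphenylsilyl ether is chosen because it must survive the two aqueous acetic acid steps (7 and 15).

Step 7
Reactants: 11 the silyl ether
Product: 12 3-deoxy-1,2-O-isopropylidene-3-C-[3-(tert-butyldiphenylsilyloxy)prop-1-en-2-yl]-α-D-allofuranose (5,6-diol)
Conditions: AcOH/H2O (7:3), rt
Reagents that add atoms: none
Why: Selective acetal hydrolysis: the terminal 5,6-dioxolane is cleaved by aqueous acetic acid at room temperature far faster than the ring-fused 1,2-acetonide, the classical differentiation of glucose diacetonide derivatives.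

Step 8
Reactants: 12 the 5,6-diol
Product: 13 5,6-O-(4-methoxybenzylidene) acetal of 12
Conditions: 4-MeOC6H4CH(OMe)2, PPTS (cat.), CH2Cl2, rt
Reagents that add atoms: 4-methoxybenzaldehyde dimethyl acetal, COc1ccc(C(OC)OC)cc1
Why: Acid-catalysed transacetalisation closes the 4-methoxybenzylidene acetal on the 1,2-diol, the new acetal centre being lost again in step 9.

Step 9
Reactants: 13 the benzylidene acetal
Product: 14 5-O-(4-methoxybenzyl) ether of 12 (6-OH free)
Conditions: i-Bu2AlH, CH2Cl2, −78 → 0 °C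
Reagents that add atoms: none
Why: Regioselective reductive acetal opening: the aluminium hydride coordinates the less hindered primary oxygen and reduces the resulting oxocarbenium ion, which leaves the 4-methoxybenzyl ether on the secondary oxygen (target O9) and frees the primary hydroxyl.

Step 10
Reactants: 14 the primary alcohol
Product: 15 C6 aldehyde (5-O-PMB hexodialdo-1,4-furanose)
Conditions: Dess–Martin periodinane, CH2Cl2, 0 °C → rt
Reagents that add atoms: none
Why: Dess–Martin oxidation gives the α-alkoxy aldehyde under non-basic conditions that do not epimerise the adjacent centre.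

Step 11
Reactants: 15 the aldehyde; 16 methylmagnesium bromide
Product: 17 C6 methyl carbinol (7-deoxyheptofuranose, C6 epimers)
Conditions: 16, THF, −78 °C
Reagents that add atoms: none
Why: Grignard addition to the aldehyde introduces C14, and the carbinol centre formed is of no consequence because it is oxidised in step 12.

Step 12
Reactants: 17 the carbinol
Product: 18 methyl ketone (sugar C6 = target C10 carbonyl, α-OPMB at C9)
Conditions: Dess–Martin periodinane, CH2Cl2, 0 °C → rt
Reagents that add atoms: none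
Why: Dess–Martin oxidation of the secondary alcohol gives the α-alkoxy methyl ketone without epimerising C9.

Step 13
Reactants: 18 the methyl ketone; 19 (chloromethyl)(isopropoxy)dimethylsilane
Product: 21 1,10-diol (tertiary C10 carbinol bearing the C14 methyl group and the C1 hydroxymethyl group), via β-hydroxysilane 20 (not isolated)
Conditions: 19, Mg, THF, rt; then 18, −78 → 0 °C; then KF, KHCO3, 30% H2O2, MeOH/THF, rt
Reagents that add atoms: hydrogen peroxide, OO
Why: Chelation-controlled (Cram chelate) Grignard addition: magnesium bridges the ketone oxygen and the O9 benzyl-type ether, the hydroxymethyl anion equivalent attacks anti to the C8 substituent and so sets C10 with the target configuration, and Tamao–Fleming oxidation of the C–Si bond then unveils the primary alcohol without touching the 1,1-disubstituted alkene that ozonolysis of a vinyl adduct would destroy.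

Step 14
Reactants: 21 the diol
Product: 22 C1 pivalate of 21 (C10 OH free)
Conditions: PivCl, pyridine, CH2Cl2, 0 °C
Reagents that add atoms: pivaloyl chloride, CC(C)(C)C(=O)Cl
Why: Acylation with pivaloyl chloride is selective for the primary over the tertiary hydroxyl, and the pivalate is stable to the acid of step 15 and the base of step 18.

Step 15
Reactants: 22 the pivalate
Product: 23 furanose lactol (1-OH and 2-OH free, anomers)
Conditions: AcOH/H2O (4:1), 65 °C
Reagents that add atoms: none
Why: Acid-catalysed hydrolysis of the 1,2-O-isopropylidene acetal gives the lactol, which can only be a furanose because O9 is etherified, while the 4-methoxybenzyl and tert-butyldiphenylsilyl ethers and the pivalate should tolerate hot aqueous acetic acid.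

Step 16
Reactants: 23 the lactol diol
Product: 24 1,2-bis-O-tert-butyldimethylsilyl furanose
Conditions: TBSCl, imidazole, DMF, rt → 40 °C
Reagents that add atoms: tert-butyl(chloro)dimethylsilane, CC(C)(C)[Si](C)(C)Cl
Why: Standard imidazole-promoted silylation caps the hemiacetal and the secondary hydroxyl at sugar C2 (target O6), while the tertiary C10 hydroxyl does not react with the silyl chloride.

Step 17
Reactants: 24 the bis-silyl ether
Product: 25 2-O-tert-butyldimethylsilyl lactol
Conditions: Bu4NF/AcOH (1:1), THF, 0 °C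
Reagents that add atoms: none
Why: Anomeric silyl ethers are silyl acetals and are cleaved by acetic acid-buffered fluoride much faster than ordinary secondary silyl ethers, the usual way of freeing a hemiacetal in carbohydrate chemistry.

Step 18
Reactants: 25 the lactol; 26 ethyl 2-[bis(2,2,2-trifluoroethoxy)phosphoryl]propanoate
Product: 27 ethyl (Z)-enoate (C3 ester, C4 methyl, 6-OTBS, 7-[3-(TBDPS-oxy)prop-1-en-2-yl], 8-OH, 9-OPMB, 10-OH, C1 pivalate)
Conditions: 26, KN(SiMe3)2, 18-crown-6, THF, −78 °C
Reagents that add atoms: none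
Why: Still–Gennari olefination of the aldehyde in equilibrium with the lactol: the electron-poor bis(trifluoroethyl) phosphonate with a dissociated potassium counter-ion eliminates from the kinetic adduct and gives the Z trisubstituted enoate, and the silyl ether on O6 prevents lactonisation to a butenolide.

Step 19
Reactants: 27 the enoate diol
Product: 28 8,10-bis-O-triethylsilyl ether of 27
Conditions: Et3SiOTf, 2,6-lutidine, CH2Cl2, −78 → 0 °C
Reagents that add atoms: triethylsilyl trifluoromethanesulfonate, CC[Si](CC)(CC)OS(=O)(=O)C(F)(F)F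
Why: The silyl triflate with 2,6-lutidine silylates both the secondary C8 and the hindered tertiary C10 hydroxyl, giving the two acid-labile ethers that are later removed together.

Step 20
Reactants: 28 the bis-silyl enoate
Product: 29 (Z)-allylic alcohol with free C1 alcohol (3,1-diol)
Conditions: i-Bu2AlH (excess), CH2Cl2, −78 °C
Reagents that add atoms: none
Why: The aluminium hydride reduces the enoate to the Z allylic alcohol and at the same time cleaves the pivalate reductively, so no separate deprotection of C1 is needed.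

Step 21
Reactants: 29 the diol
Product: 30 (Z)-enal (C3 aldehyde, C1 alcohol free)
Conditions: MnO2, CH2Cl2, rt
Reagents that add atoms: none
Why: MnO2 oxidises allylic alcohols selectively, so only the C3 alcohol is taken to the Z enal and the saturated, neopentyl-type C1 alcohol is left.

Step 22
Reactants: 30 the enal; 31 (trimethylsilyl)diazomethane
Product: 32 (Z)-enyne with free C1 alcohol
Conditions: 31, n-BuLi, THF, −78 °C; then 30, −78 → 0 °C
Reagents that add atoms: none
Why: Colvin rearrangement: the lithiated silyl diazomethane adds to the aldehyde, silanolate and N2 are lost, and the alkylidene carbene undergoes a 1,2-hydrogen shift to the terminal alkyne at low temperature, which avoids the methanol conjugate addition and Z/E isomerisation that enals suffer under Ohira–Bestmann conditions.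

Step 23
Reactants: 32 the enyne alcohol
Product: 33 C1 aldehyde
Conditions: Dess–Martin periodinane, NaHCO3, CH2Cl2, 0 °C
Reagents that add atoms: none
Why: Buffered Dess–Martin oxidation converts the hindered primary alcohol into the non-enolisable aldehyde and leaves alkyne, alkenes and silyl ethers alone.

Step 24
Reactants: 33 the aldehyde
Product: 34 C1 carboxylic acid
Conditions: NaClO2, NaH2PO4, 2-methylbut-2-ene, t-BuOH/H2O, 0 °C → rt
Reagents that add atoms: sodium chlorite, [Na+].[O-]Cl=O
Why: Pinnick oxidation takes the α-quaternary aldehyde to the acid, the alkene scavenger trapping hypochlorous acid before it can attack the enyne or the methylene group.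

Step 25
Reactants: 34 the acid
Product: 35 seco alkyne S-ethyl thioester (C2–H alkyne, Z C4=C5, 6-OTBS, 8-OTES, 9-OPMB, 10-OTES, 12-OTBDPS, C1 thioester)
Conditions: EtSH, DCC, DMAP (cat.), CH2Cl2, 0 °C → rt
Reagents that add atoms: ethanethiol, CCS
Why: Steglich-type carbodiimide coupling with a thiol is the standard mild thioesterification, and the acid has no α-hydrogen to epimerise or to form a ketene.

Step 26
Reactants: 35 the seco alkyne thioester
Product: 36 ten-membered enynone (C1 ketone, C2≡C3, Z C4=C5; protecting groups as in 35)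
Conditions: PdCl2(dppf) (20 mol%), P(2-furyl)3, CuI (2 equiv), Et3N/DMF (1:5), 50 °C, syringe-pump addition of 35 to 1 mM, argon
Reagents that add atoms: none
Why: PdCl2(dppf) is reduced in situ to zerovalent palladium, which inserts into the C1–S bond of the thioester; CuI and Et3N turn the C2–H alkyne into the copper acetylide, which transmetalates while copper takes up the thiolate, and reductive elimination from the acyl(alkynyl) divalent palladium species forms C1–C2. The closest known reaction is the intermolecular Pd/Cu coupling of thioesters with terminal alkynes to ynones (an acyl Sonogashira coupling), here run in ring-closing mode, with palladium-mediated closures of ten-membered enediyne rings as the nearest ring-size analogy. The ten-membered carbocycle C1–C10 closes by reductive elimination from an eleven-membered palladacycle, the new bond being made end-on at the sp carbon C2, so that no transannular approach across the ring is required. No stereocentre is formed, and C10, being quaternary, cannot epimerise. The step needs cyclisation to outrun oligomerisation and oxidative alkyne dimerisation with the Z C4=C5 bond intact: slow addition to high dilution under argon, the cis alkene that points C3 towards C6–C10, and the quaternary C10 next to four contiguous substituted carbons bias the chain towards the folded conformer. The C10 triethylsilyl ether keeps the hydroxyl from adding to the new ynone under the basic copper conditions, so that the unbridged ring can be isolated.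

Step 27
Reactants: 36 the enynone
Product: 37 8,10-dihydroxy enynone
Conditions: HF·pyridine, pyridine, THF, 0 °C
Reagents that add atoms: none
Why: Fluoride-mediated desilylation: triethylsilyl ethers are cleaved by pyridine-buffered HF·pyridine much faster than the tert-butyldimethylsilyl and tert-butyldiphenylsilyl ethers, which stay on O6 and O12.

Step 28
Reactants: 37 the hydroxy ynone
Product: 38 bridged 3(2H)-furanone (O bridge C3–O–C10, C8 OH free)
Conditions: AuCl3 (5 mol%), CH2Cl2, rt
Reagents that add atoms: none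
Why: Gold-catalysed cycloisomerisation of a γ-hydroxy ynone: AuCl3 activates the triple bond, the C10 hydroxyl adds 5-endo-dig to C3 and protodeauration gives the 3(2H)-furanone, while O6 is still silylated and so cannot add to C3 to give a furan.

Step 29
Reactants: 38 the furanone alcohol; 39 methacrylic anhydride
Product: 40 C8 methacrylate
Conditions: 39, Et3N, DMAP (cat.), CH2Cl2, 0 °C → rt
Reagents that add atoms: none
Why: DMAP-catalysed acylation of the only free hydroxyl (C8), with C9 still carrying its benzyl-type ether, fixes the position of the ester without any regioselectivity problem.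

Step 30
Reactants: 40 the methacrylate
Product: 41 6,12-diol
Conditions: HF·pyridine, THF, 0 °C → rt
Reagents that add atoms: none
Why: HF·pyridine removes the secondary tert-butyldimethylsilyl and the primary tert-butyldiphenylsilyl ether under non-basic conditions that the methacrylate and the furanone tolerate.

Step 31
Reactants: 41 the diol
Product: 44 9-O-(4-methoxybenzyl) ether of the target, via hydroxy aldehyde 42 (not isolated), via lactol 43 (not isolated)
Conditions: TEMPO (cat.), PhI(OAc)2, CH2Cl2, rt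
Reagents that add atoms: none
Why: TEMPO/PhI(OAc)2 oxidative lactonisation: the oxoammonium salt oxidises the primary allylic alcohol first, the C6 hydroxyl closes on the aldehyde to the five-membered lactol and a second oxidation gives the α-methylene γ-lactone, C8 being acylated and C9 etherified so that only the 6,12-lactone can form.

Step 32
Reactants: 44 the protected target
Product: 45 target CNP0252578.5
Conditions: DDQ, CH2Cl2/pH 7 buffer, 0 °C
Reagents that add atoms: none
Why: Oxidative cleavage of the 4-methoxybenzyl ether by DDQ (benzylic hydride abstraction, hydrolysis of the oxocarbenium ion) runs under neutral conditions that spare the esters, the lactone and the dienyl furanone.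

Compound list
1 | 1,2:5,6-di-O-isopropylidene-α-D-glucofuranose | CC1(C)O[C@H]2O[C@H]([C@H]3COC(C)(C)O3)[C@H](O)[C@H]2O1 | starting material
2 | 1,2:5,6-di-O-isopropylidene-α-D-ribo-hexofuranos-3-ulose | CC1(C)O[C@H]2O[C@H]([C@H]3COC(C)(C)O3)C(=O)[C@H]2O1 | intermediate
3 | triethyl phosphonoacetate | CCOC(=O)CP(=O)(OCC)OCC | starting material
4 | 3-deoxy-3-C-(ethoxycarbonylmethylene)-1,2:5,6-di-O-isopropylidene-α-D-ribo-hexofuranose (E/Z) | CC1(C)O[C@H]2O[C@H]([C@H]3COC(C)(C)O3)C(=CC(=O)OCC)[C@H]2O1 | intermediate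
5 | 3-deoxy-3-C-(ethoxycarbonylmethyl)-1,2:5,6-di-O-isopropylidene-α-D-allofuranose | CC1(C)O[C@H]2O[C@H]([C@H]3COC(C)(C)O3)[C@@H](CC(=O)OCC)[C@H]2O1 | intermediate
6 | N,N-dimethylmethyleneiminium iodide | C=[N+](C)C.[I-] | starting material
7 | Mannich base, ethyl 3-(dimethylamino)-2-(allofuranos-3-yl)propanoate | CC1(C)O[C@H]2O[C@H]([C@H]3COC(C)(C)O3)[C@@H](C(CN(C)C)C(=O)OCC)[C@H]2O1 | intermediate
8 | trimethylammonium iodide of 7 | CC1(C)O[C@H]2O[C@H]([C@H]3COC(C)(C)O3)[C@@H](C(C[N+](C)(C)C)C(=O)OCC)[C@H]2O1.[I-] | intermediate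
9 | ethyl 2-(3-deoxy-1,2:5,6-di-O-isopropylidene-α-D-allofuranos-3-yl)prop-2-enoate | CC1(C)O[C@H]2O[C@H]([C@H]3COC(C)(C)O3)[C@@H](C(=C)C(=O)OCC)[C@H]2O1 | intermediate
10 | 2-(3-deoxy-1,2:5,6-di-O-isopropylidene-α-D-allofuranos-3-yl)prop-2-en-1-ol | CC1(C)O[C@H]2O[C@H]([C@H]3COC(C)(C)O3)[C@@H](C(=C)CO)[C@H]2O1 | intermediate
11 | tert-butyldiphenylsilyl ether of 10 | CC1(C)O[C@H]2O[C@H]([C@H]3COC(C)(C)O3)[C@@H](C(=C)CO[Si](c3ccccc3)(c3ccccc3)C(C)(C)C)[C@H]2O1 | intermediate
12 | 5,6-diol (1,2-O-isopropylidene, 3-C-[3-(TBDPS-oxy)prop-1-en-2-yl], allo) | CC1(C)O[C@H]2O[C@H]([C@H](O)CO)[C@@H](C(=C)CO[Si](c3ccccc3)(c3ccccc3)C(C)(C)C)[C@H]2O1 | intermediate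
13 | 5,6-O-(4-methoxybenzylidene) acetal of 12 | CC1(C)O[C@H]2O[C@H]([C@H]3COC(c4ccc(OC)cc4)O3)[C@@H](C(=C)CO[Si](c3ccccc3)(c3ccccc3)C(C)(C)C)[C@H]2O1 | intermediate
14 | 5-O-(4-methoxybenzyl) ether of 12 | CC1(C)O[C@H]2O[C@H]([C@H](OCc3ccc(OC)cc3)CO)[C@@H](C(=C)CO[Si](c3ccccc3)(c3ccccc3)C(C)(C)C)[C@H]2O1 | intermediate
15 | C6 aldehyde of 14 | CC1(C)O[C@H]2O[C@H]([C@H](OCc3ccc(OC)cc3)C=O)[C@@H](C(=C)CO[Si](c3ccccc3)(c3ccccc3)C(C)(C)C)[C@H]2O1 | intermediate
16 | methylmagnesium bromide | C[Mg]Br | starting material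
17 | C6 methyl carbinol (epimers) | CC1(C)O[C@H]2O[C@H]([C@H](OCc3ccc(OC)cc3)C(C)O)[C@@H](C(=C)CO[Si](c3ccccc3)(c3ccccc3)C(C)(C)C)[C@H]2O1 | intermediate
18 | C6 methyl ketone | CC1(C)O[C@H]2O[C@H]([C@H](OCc3ccc(OC)cc3)C(C)=O)[C@@H](C(=C)CO[Si](c3ccccc3)(c3ccccc3)C(C)(C)C)[C@H]2O1 | intermediate
19 | (chloromethyl)(isopropoxy)dimethylsilane | ClC[Si](C)(C)OC(C)C | starting material
20 | tertiary β-hydroxysilane (C10 carbinol with CH2SiMe2(Oi-Pr)) | CC1(C)O[C@H]2O[C@H]([C@H](OCc3ccc(OC)cc3)[C@@](C)(O)C[Si](C)(C)OC(C)C)[C@@H](C(=C)CO[Si](c3ccccc3)(c3ccccc3)C(C)(C)C)[C@H]2O1 | intermediate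
21 | 1,10-diol | CC1(C)O[C@H]2O[C@H]([C@H](OCc3ccc(OC)cc3)[C@@](C)(O)CO)[C@@H](C(=C)CO[Si](c3ccccc3)(c3ccccc3)C(C)(C)C)[C@H]2O1 | intermediate
22 | C1 pivalate of 21 | CC1(C)O[C@H]2O[C@H]([C@H](OCc3ccc(OC)cc3)[C@@](C)(O)COC(=O)C(C)(C)C)[C@@H](C(=C)CO[Si](c3ccccc3)(c3ccccc3)C(C)(C)C)[C@H]2O1 | intermediate
23 | furanose lactol (1,2-diol, anomers) | OC1O[C@H]([C@H](OCc2ccc(OC)cc2)[C@@](C)(O)COC(=O)C(C)(C)C)[C@@H](C(=C)CO[Si](c2ccccc2)(c2ccccc2)C(C)(C)C)[C@H]1O | intermediate
24 | 1,2-bis-O-TBS furanose | CC(C)(C)[Si](C)(C)OC1O[C@H]([C@H](OCc2ccc(OC)cc2)[C@@](C)(O)COC(=O)C(C)(C)C)[C@@H](C(=C)CO[Si](c2ccccc2)(c2ccccc2)C(C)(C)C)[C@H]1O[Si](C)(C)C(C)(C)C | intermediate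
25 | 2-O-TBS lactol | OC1O[C@H]([C@H](OCc2ccc(OC)cc2)[C@@](C)(O)COC(=O)C(C)(C)C)[C@@H](C(=C)CO[Si](c2ccccc2)(c2ccccc2)C(C)(C)C)[C@H]1O[Si](C)(C)C(C)(C)C | intermediate
26 | ethyl 2-[bis(2,2,2-trifluoroethoxy)phosphoryl]propanoate | CCOC(=O)C(C)P(=O)(OCC(F)(F)F)OCC(F)(F)F | starting material
27 | ethyl (Z)-enoate, 8,10-diol, C1 pivalate | CCOC(=O)/C(C)=C\[C@H](O[Si](C)(C)C(C)(C)C)[C@H](C(=C)CO[Si](c1ccccc1)(c1ccccc1)C(C)(C)C)[C@H](O)[C@H](OCc1ccc(OC)cc1)[C@@](C)(O)COC(=O)C(C)(C)C | intermediate
28 | 8,10-bis-O-TES ether of 27 | CCOC(=O)/C(C)=C\[C@H](O[Si](C)(C)C(C)(C)C)[C@H](C(=C)CO[Si](c1ccccc1)(c1ccccc1)C(C)(C)C)[C@H](O[Si](CC)(CC)CC)[C@H](OCc1ccc(OC)cc1)[C@@](C)(O[Si](CC)(CC)CC)COC(=O)C(C)(C)C | intermediate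
29 | (Z)-allylic alcohol, C1 alcohol free | OC/C(C)=C\[C@H](O[Si](C)(C)C(C)(C)C)[C@H](C(=C)CO[Si](c1ccccc1)(c1ccccc1)C(C)(C)C)[C@H](O[Si](CC)(CC)CC)[C@H](OCc1ccc(OC)cc1)[C@@](C)(O[Si](CC)(CC)CC)CO | intermediate
30 | (Z)-enal, C1 alcohol free | O=C/C(C)=C\[C@H](O[Si](C)(C)C(C)(C)C)[C@H](C(=C)CO[Si](c1ccccc1)(c1ccccc1)C(C)(C)C)[C@H](O[Si](CC)(CC)CC)[C@H](OCc1ccc(OC)cc1)[C@@](C)(O[Si](CC)(CC)CC)CO | intermediate
31 | (trimethylsilyl)diazomethane | C[Si](C)(C)C=[N+]=[N-] | starting material
32 | (Z)-enyne C1 alcohol | C#C/C(C)=C\[C@H](O[Si](C)(C)C(C)(C)C)[C@H](C(=C)CO[Si](c1ccccc1)(c1ccccc1)C(C)(C)C)[C@H](O[Si](CC)(CC)CC)[C@H](OCc1ccc(OC)cc1)[C@@](C)(O[Si](CC)(CC)CC)CO | intermediate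
33 | (Z)-enyne C1 aldehyde | C#C/C(C)=C\[C@H](O[Si](C)(C)C(C)(C)C)[C@H](C(=C)CO[Si](c1ccccc1)(c1ccccc1)C(C)(C)C)[C@H](O[Si](CC)(CC)CC)[C@H](OCc1ccc(OC)cc1)[C@@](C)(O[Si](CC)(CC)CC)C=O | intermediate
34 | (Z)-enyne C1 carboxylic acid | C#C/C(C)=C\[C@H](O[Si](C)(C)C(C)(C)C)[C@H](C(=C)CO[Si](c1ccccc1)(c1ccccc1)C(C)(C)C)[C@H](O[Si](CC)(CC)CC)[C@H](OCc1ccc(OC)cc1)[C@@](C)(O[Si](CC)(CC)CC)C(=O)O | intermediate
35 | seco alkyne S-ethyl thioester | C#C/C(C)=C\[C@H](O[Si](C)(C)C(C)(C)C)[C@H](C(=C)CO[Si](c1ccccc1)(c1ccccc1)C(C)(C)C)[C@H](O[Si](CC)(CC)CC)[C@H](OCc1ccc(OC)cc1)[C@@](C)(O[Si](CC)(CC)CC)C(=O)SCC | intermediate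
36 | ten-membered enynone | CC[Si](CC)(CC)O[C@H]1[C@@H](C(=C)CO[Si](c2ccccc2)(c2ccccc2)C(C)(C)C)[C@@H](O[Si](C)(C)C(C)(C)C)/C=C(/C)C#CC(=O)[C@](C)(O[Si](CC)(CC)CC)[C@H]1OCc2ccc(OC)cc2 | intermediate
37 | 8,10-dihydroxy enynone | O[C@H]1[C@@H](C(=C)CO[Si](c2ccccc2)(c2ccccc2)C(C)(C)C)[C@@H](O[Si](C)(C)C(C)(C)C)/C=C(/C)C#CC(=O)[C@](C)(O)[C@H]1OCc2ccc(OC)cc2 | intermediate
38 | bridged 3(2H)-furanone, C8 alcohol | O[C@H]1[C@@H](C(=C)CO[Si](c2ccccc2)(c2ccccc2)C(C)(C)C)[C@@H](O[Si](C)(C)C(C)(C)C)/C=C(/C)C2=CC(=O)[C@](C)(O2)[C@H]1OCc2ccc(OC)cc2 | intermediate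
39 | methacrylic anhydride | C=C(C)C(=O)OC(=O)C(C)=C | starting material
40 | C8 methacrylate of 38 | C=C(C)C(=O)O[C@H]1[C@@H](C(=C)CO[Si](c2ccccc2)(c2ccccc2)C(C)(C)C)[C@@H](O[Si](C)(C)C(C)(C)C)/C=C(/C)C2=CC(=O)[C@](C)(O2)[C@H]1OCc2ccc(OC)cc2 | intermediate
41 | 6,12-diol | C=C(C)C(=O)O[C@H]1[C@@H](C(=C)CO)[C@@H](O)/C=C(/C)C2=CC(=O)[C@](C)(O2)[C@H]1OCc2ccc(OC)cc2 | intermediate
42 | C12 aldehyde, C6 alcohol | C=C(C)C(=O)O[C@H]1[C@@H](C(=C)C=O)[C@@H](O)/C=C(/C)C2=CC(=O)[C@](C)(O2)[C@H]1OCc2ccc(OC)cc2 | intermediate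
43 | 6,12-lactol | C=C(C)C(=O)O[C@H]1[C@H]2C(=C)C(O)O[C@H]2/C=C(/C)C2=CC(=O)[C@](C)(O2)[C@H]1OCc2ccc(OC)cc2 | intermediate
44 | 9-O-(4-methoxybenzyl) ether of the target | C=C(C)C(=O)O[C@H]1[C@H]2C(=C)C(=O)O[C@H]2/C=C(/C)C2=CC(=O)[C@](C)(O2)[C@H]1OCc2ccc(OC)cc2 | intermediate
45 | CNP0252578.5, (4Z,6S,7S,8S,9S,10R)-9-hydroxy-8-methacryloyloxy-1-oxo-3,10-epoxygermacra-2,4,11(13)-trien-12,6-olide | C=C(C)C(=O)O[C@H]1[C@H]2C(=C)C(=O)O[C@H]2/C=C(/C)C2=CC(=O)[C@](C)(O2)[C@H]1O | target

Total step count: 32. Longest linear sequence: 32 steps (the route is linear from 1 to 45).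

Steps most likely to fail

Step 26. The acyl(alkynyl)palladium intermediate may fail to form within one molecule, so that intermolecular coupling to dimers and oligomers, or copper-mediated oxidative dimerisation of the alkyne, takes over. The fallback sets out from aldehyde 33 and closes the same C1–C2 bond at the aldehyde oxidation level. The alkyne is iodinated (N-iodosuccinimide, AgNO3 cat., acetone) to the iodoalkyne aldehyde F1. A Nozaki–Hiyama–Kishi reaction (CrCl2, NiCl2 cat., THF, high dilution), the way strained enediyne rings are closed, should give the ten-membered propargylic alcohol F2. Dess–Martin oxidation brings the route back at enynone 36.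

Step 18. Slow opening of the lactol can allow the liberated C8 alkoxide to add to the new enoate (oxa-Michael closure to a tetrahydrofuran), the C6 silyl group to migrate, or the Z/E ratio to erode on warming. The fallback sets out from lactol 25 and makes the Z alkene as a vinyl iodide, which cannot undergo conjugate addition. Stork–Zhao olefination with the ylide from (1-iodoethyl)triphenylphosphonium iodide and NaN(SiMe3)2 (THF, −78 °C) should give the (Z)-vinyl iodide diol F3. Silylation (Et3SiOTf, 2,6-lutidine) gives the bis-triethylsilyl ether F4. Sonogashira coupling with ethynyltrimethylsilane (Pd(PPh3)4, CuI, i-Pr2NH) gives the silylated enyne pivalate F5. i-Bu2AlH removes the pivalate to give the silylated enyne alcohol F6, and K2CO3 in MeOH removes the C-silyl group, which returns the route at enyne alcohol 32.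

Step 28. The transannular 5-endo closure builds a bridged bicycle with a bridgehead double bond; the gold-activated ynone may instead be hydrated, be attacked by the free C8 hydroxyl, or decompose under the Lewis-acidic metal. The fallback sets out from 37 and uses the classical amine route to 3(2H)-furanones. Conjugate addition of Et2NH (EtOH, rt) gives the enaminone F7. Dilute aqueous acetic acid in THF then lets the C10 hydroxyl add to C3 and expel diethylamine, which returns the route at furanone 38.

Further compounds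
F1 | step 26 | iodoalkyne aldehyde (33 with iodine on C2) | IC#C/C(C)=C\[C@H](O[Si](C)(C)C(C)(C)C)[C@H](C(=C)CO[Si](c1ccccc1)(c1ccccc1)C(C)(C)C)[C@H](O[Si](CC)(CC)CC)[C@H](OCc1ccc(OC)cc1)[C@@](C)(O[Si](CC)(CC)CC)C=O
F2 | step 26 | ten-membered propargylic alcohol (C1 carbinol of 36, C1 epimers) | CC[Si](CC)(CC)O[C@H]1[C@@H](C(=C)CO[Si](c2ccccc2)(c2ccccc2)C(C)(C)C)[C@@H](O[Si](C)(C)C(C)(C)C)/C=C(/C)C#CC(O)[C@](C)(O[Si](CC)(CC)CC)[C@H]1OCc2ccc(OC)cc2
F3 | step 18 | (Z)-vinyl iodide 8,10-diol, C1 pivalate | I/C(C)=C\[C@H](O[Si](C)(C)C(C)(C)C)[C@H](C(=C)CO[Si](c1ccccc1)(c1ccccc1)C(C)(C)C)[C@H](O)[C@H](OCc1ccc(OC)cc1)[C@@](C)(O)COC(=O)C(C)(C)C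
F4 | step 18 | 8,10-bis-O-triethylsilyl ether of F3 | I/C(C)=C\[C@H](O[Si](C)(C)C(C)(C)C)[C@H](C(=C)CO[Si](c1ccccc1)(c1ccccc1)C(C)(C)C)[C@H](O[Si](CC)(CC)CC)[C@H](OCc1ccc(OC)cc1)[C@@](C)(O[Si](CC)(CC)CC)COC(=O)C(C)(C)C
F5 | step 18 | C2-trimethylsilyl (Z)-enyne, C1 pivalate | C[Si](C)(C)C#C/C(C)=C\[C@H](O[Si](C)(C)C(C)(C)C)[C@H](C(=C)CO[Si](c1ccccc1)(c1ccccc1)C(C)(C)C)[C@H](O[Si](CC)(CC)CC)[C@H](OCc1ccc(OC)cc1)[C@@](C)(O[Si](CC)(CC)CC)COC(=O)C(C)(C)C
F6 | step 18 | C2-trimethylsilyl derivative of 32 | C[Si](C)(C)C#C/C(C)=C\[C@H](O[Si](C)(C)C(C)(C)C)[C@H](C(=C)CO[Si](c1ccccc1)(c1ccccc1)C(C)(C)C)[C@H](O[Si](CC)(CC)CC)[C@H](OCc1ccc(OC)cc1)[C@@](C)(O[Si](CC)(CC)CC)CO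
F7 | step 28 | C3 diethylamino enaminone of 37 | O[C@H]1[C@@H](C(=C)CO[Si](c2ccccc2)(c2ccccc2)C(C)(C)C)[C@@H](O[Si](C)(C)C(C)(C)C)/C=C(/C)C(N(CC)CC)=CC(=O)[C@](C)(O)[C@H]1OCc2ccc(OC)cc2
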